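**Strategy.** The plan rests on the five-membered ring (C1, C2, C3, C3a, C8a; azulene numbering): its oxygens at C1 and C3 flank C2 as in the adduct of a 2-oxyallyl cation (C8a–C1–C2) with an enol ether (C3a=C3). An intramolecular (3+2) cycloaddition of a 2-siloxyallyl cation with a (Z)-silyl enol ether, linked through C4–C8, forms C2–C3 and C3a–C8a in one operation, closes both the cyclopentanone and the cycloheptene, and sets C3, C3a and the quaternary C8a from the lone C4 stereocentre. The precursor is an acyclic bis(silyl enol ether) bearing a tertiary allylic chloride, made from a chloro diketone.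

Key step: step 13

Remark: azulene numbering is used for the core (C1 acetate, C3 tertiary hydroxyl, C3a ring-fusion CH, C4 aryl ester, C6=C7 alkene, C8a angular methyl). THP ethers 10–13 are mixtures at the acetal carbon. Compounds 19–22 are mixtures of both epimers at the chlorine-bearing carbon, which becomes planar in step 13.

**Step 1**
Reactants: 1 2-methylpropanal; 2 propane-1,3-dithiol
Product: 3 2-isopropyl-1,3-dithiane
Conditions: BF3·OEt2 (cat.), CH2Cl2, 0 °C to rt
Reagents that add atoms: none
Why: Lewis acid-catalysed dithioacetalisation of an aldehyde should give the acyl anion equivalent for C3; no stereocentre is formed.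

**Step 2**
Reactants: 3 2-isopropyl-1,3-dithiane; 4 (R)-epichlorohydrin
Product: 6 (R)-2-isopropyl-2-(oxiran-2-ylmethyl)-1,3-dithiane, via 2-lithio-2-isopropyl-1,3-dithiane 5 (not isolated)
Conditions: n-BuLi, THF, −20 °C; then 4, −78 °C to rt
Reagents that add atoms: none
Why: Corey–Seebach alkylation in which the dithiane anion opens the epoxide at its CH2 terminus and the alkoxide then displaces chloride to re-form an epoxide, so the stereocentre of 4 (future C4) is carried over without any of its bonds being broken.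

**Step 3**
Reactants: 7 but-2-yn-1-ol
Product: 9 (Z)-3-iodobut-2-en-1-ol, via cyclic alkenylalanate 8 (not isolated)
Conditions: NaAlH2(OCH2CH2OCH3)2, THF, 0 °C to rt; then I2, −78 °C
Reagents that add atoms: iodine, II
Why: hydroxyl-directed trans-hydroalumination of a propargylic alcohol followed by iodinolysis with retention should fix the Z geometry (iodine cis to CH2OH) that later becomes the ring alkene.

**Step 4**
Reactants: 9 (Z)-3-iodobut-2-en-1-ol
Product: 10 2-{[(Z)-3-iodobut-2-en-1-yl]oxy}tetrahydro-2H-pyran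
Conditions: 3,4-dihydro-2H-pyran, PPTS (cat.), CH2Cl2, rt
Reagents that add atoms: 3,4-dihydro-2H-pyran, C1=COCCC1
Why: acid-catalysed acetalisation; an acetal is chosen because, unlike a silyl ether, it cannot undergo 1,4-silyl migration in the cis-alkenyllithium of step 5.

**Step 5**
Reactants: 10 THP ether of the iodo alcohol; 6 (R)-epoxide
Product: 12 (2S,4Z)-1-(2-isopropyl-1,3-dithian-2-yl)-4-methyl-6-(tetrahydro-2H-pyran-2-yloxy)hex-4-en-2-ol, via (Z)-alkenyllithium 11 (not isolated)
Conditions: t-BuLi (2 equiv), Et2O, −78 °C; then 6, BF3·OEt2, −78 °C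
Reagents that add atoms: none
Why: iodine–lithium exchange with retention of alkene geometry followed by BF3-promoted SN2 opening of the terminal epoxide at CH2 should join the fragments; the carbinol centre is not touched (its descriptor changes to S only through priorities).

**Step 6**
Reactants: 12 homoallylic alcohol
Product: 13 tert-butyl{[(2S,4Z)-1-(2-isopropyl-1,3-dithian-2-yl)-4-methyl-6-(tetrahydro-2H-pyran-2-yloxy)hex-4-en-2-yl]oxy}dimethylsilane
Conditions: TBSCl, imidazole, DMAP (cat.), DMF, rt to 40 °C
Reagents that add atoms: tert-butyl(chloro)dimethylsilane, CC(C)(C)[Si](C)(C)Cl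
Why: standard silylation of a secondary alcohol; silyl triflates are avoided because they would cleave the THP acetal.

**Step 7**
Reactants: 13 TBS/THP bis-ether
Product: 14 {[(2S,4Z)-6-bromo-1-(2-isopropyl-1,3-dithian-2-yl)-4-methylhex-4-en-2-yl]oxy}(tert-butyl)dimethylsilane
Conditions: PPh3, CBr4, CH2Cl2, 0 °C to rt
Reagents that add atoms: tetrabromomethane, BrC(Br)(Br)Br
Why: Appel-type conversion of a THP ether directly into the bromide should give the primary allylic bromide with the Z geometry intact, the secondary TBS ether and the dithiane being inert.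

**Step 8**
Reactants: 15 2-chloropropanoyl chloride (racemic); 16 N,O-dimethylhydroxylamine hydrochloride
Product: 17 2-chloro-N-methoxy-N-methylpropanamide (racemic)
Conditions: Et3N, CH2Cl2, 0 °C
Reagents that add atoms: none
Why: acylation of the hydroxylamine by an acid chloride (Weinreb amide formation).

**Step 9**
Reactants: 14 allylic bromide; 17 chloro Weinreb amide
Product: 19 (4Z,7S)-7-[(tert-butyldimethylsilyl)oxy]-2-chloro-8-(2-isopropyl-1,3-dithian-2-yl)-N-methoxy-N,2,5-trimethyloct-4-enamide (both C2 epimers), via lithium enolate of 17 18 (not isolated)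
Conditions: LiN(SiMe3)2, THF, −78 °C; then 14, DMPU, −78 to −40 °C
Reagents that add atoms: none
Why: SN2 alkylation of an amide enolate by a primary allylic bromide should build the chlorine-bearing quaternary carbon (future C8a); its configuration is not controlled and does not matter.

**Step 10**
Reactants: 19 chloro Weinreb amide
Product: 20 (5Z,8S)-8-[(tert-butyldimethylsilyl)oxy]-3-chloro-9-(2-isopropyl-1,3-dithian-2-yl)-3,6-dimethylnon-5-en-2-one
Conditions: MeMgBr, THF, 0 °C
Reagents that add atoms: methylmagnesium bromide, C[Mg]Br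
Why: Weinreb ketone synthesis; the chelated tetrahedral intermediate should prevent over-addition and the amide has no α-hydrogen to lose.

**Step 11**
Reactants: 20 chloro ketone dithiane
Product: 21 (5Z,8S)-8-[(tert-butyldimethylsilyl)oxy]-3-chloro-3,6,11-trimethyldodec-5-ene-2,10-dione
Conditions: MeI, CaCO3, MeCN/H2O (4:1), 45 °C
Reagents that add atoms: water, O
Why: S-alkylative hydrolysis of the dithioacetal under neutral, non-oxidising conditions should unveil the isopropyl ketone without touching the alkene, the silyl ether or the tertiary chloride.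

**Step 12**
Reactants: 21 chloro diketone
Product: 22 (3Z,5S,7Z)-5-[(tert-butyldimethylsilyl)oxy]-10-chloro-2,7,10-trimethyl-3,11-bis[(trimethylsilyl)oxy]dodeca-3,7,11-triene (used crude)
Conditions: LiN(SiMe3)2 (2.4 equiv), Me3SiCl (in situ quench), THF, −78 °C
Reagents that add atoms: chlorotrimethylsilane, C[Si](C)(C)Cl
Why: kinetic enolisation with internal silyl quench should take the methyl ketone at CH3 (its other α-carbon is quaternary) and the isopropyl ketone at the less hindered CH2; the Z enol silane is expected because the isopropyl group avoids the position cis to the chain.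

**Step 13**
Reactants: 22 bis(silyl enol ether)
Product: 25 (3R,3aS,4S,8aR)-3,4-dihydroxy-3-isopropyl-6,8a-dimethyl-3,3a,4,5,8,8a-hexahydroazulen-1(2H)-one, via 2-siloxyallyl cation triflate 23 (not isolated), via bis-silylated cycloadduct 24 (not isolated)
Conditions: AgOSO2CF3, 2,6-di-tert-butyl-4-methylpyridine, CH2Cl2 (0.005 M), −78 to −40 °C; then HF·pyridine, pyridine, THF, 0 °C to rt
Reagents that add atoms: none
Why: AgOSO2CF3 should abstract the tertiary allylic chloride to give the 2-siloxyallyl cation 23, whose tertiary terminus (future C8a) is attacked by the β-carbon of the tethered (Z)-silyl enol ether (future C3a), after which the siloxycarbenium ion at C3 is captured by the enol-silane carbon C2 and loss of Me3Si+ leaves the cyclopentanone 24. The closest known reaction type is the (3+2) cyclopentanone annulation of 2-siloxyallyl cations with silyl enol ethers and alkenes, here run intramolecularly. The cycloheptene closes in a 7-exo-trig cation–enol ether addition and the cyclopentanone in a 5-(enolendo)-exo-trig Mukaiyama-type closure, suprafacial on both partners. C3a is set by allylic 1,3-strain in the Z enol ether (C4–H in the enol plane, so the cation tethered through C5 adds anti to the OTBS group), C8a by a chair-like cycloheptene transition state that keeps the OTBS group, C3 and the siloxyvinyl arm pseudo-equatorial and only the methyl group pseudo-axial (trans ring fusion), and C3 by retention of the Z geometry in the suprafacial closure (oxygen cis to C4 and to the angular methyl). The step needs regioselectivity for the hindered tertiary terminus, which the tether secures (bonding at C2 would need a nine-membered ring), and chemoselectivity over the C6=C7 alkene, which is far less nucleophilic than the enol silane and can reach only C2 of the cation along an in-plane, stereoelectronically poor trajectory; high dilution and the hindered pyridine should suppress oligomerisation and protodesilylation. HF·pyridine then cleaves the tertiary Me3Si ether and the secondary TBS ether to give 25.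

**Step 14**
Reactants: 25 diol ketone; 26 4-acetoxybenzoyl chloride
Product: 27 (3R,3aS,4S,8aR)-3-hydroxy-3-isopropyl-6,8a-dimethyl-1-oxo-1,2,3,3a,4,5,8,8a-octahydroazulen-4-yl 4-acetoxybenzoate
Conditions: pyridine, DMAP (cat.), CH2Cl2, 0 °C to rt
Reagents that add atoms: none
Why: DMAP-catalysed acylation should take the secondary C4 hydroxyl and leave the hindered tertiary C3 hydroxyl free.

**Step 15**
Reactants: 27 keto ester
Product: 28 (1S,3R,3aS,4S,8aR)-1,3-dihydroxy-3-isopropyl-6,8a-dimethyl-1,2,3,3a,4,5,8,8a-octahydroazulen-4-yl 4-acetoxybenzoate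
Conditions: Me4NBH(OAc)3, MeCN/AcOH (1:1), −20 °C
Reagents that add atoms: none
Why: Evans–Saksena directed reduction, in which the C3 hydroxyl binds boron and delivers hydride to its own face of the C1 ketone, should give the 1,3-trans diol (C1–OH trans to C3–OH) and spare both esters.

**Step 16**
Reactants: 28 diol
Product: 29 (1S,3R,3aS,4S,8aR)-1-acetoxy-3-hydroxy-3-isopropyl-6,8a-dimethyl-1,2,3,3a,4,5,8,8a-octahydroazulen-4-yl 4-acetoxybenzoate
Conditions: Ac2O, pyridine, DMAP (cat.), CH2Cl2, rt
Reagents that add atoms: acetic anhydride, CC(=O)OC(C)=O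
Why: acetylation should occur at the secondary C1 hydroxyl only, the tertiary C3 hydroxyl being too hindered under these conditions.

**Step 17**
Reactants: 29 diacetate
Product: 30 (1S,3R,3aS,4S,8aR)-1-acetoxy-3-hydroxy-3-isopropyl-6,8a-dimethyl-1,2,3,3a,4,5,8,8a-octahydroazulen-4-yl 4-hydroxybenzoate (target, CNP0275279.1)
Conditions: pyrrolidine, CH2Cl2, 0 °C
Reagents that add atoms: none
Why: chemoselective aminolysis of the aryl acetate (phenoxide leaving group) should free the phenol while the alkyl acetate and the benzoate ester remain.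

**Compound list**

1 | 2-methylpropanal | CC(C)C=O | starting material
2 | propane-1,3-dithiol | SCCCS | starting material
3 | 2-isopropyl-1,3-dithiane | CC(C)C1SCCCS1 | intermediate
4 | (R)-epichlorohydrin | ClC[C@H]1CO1 | starting material
5 | 2-lithio-2-isopropyl-1,3-dithiane | [Li]C1(C(C)C)SCCCS1 | intermediate (not isolated)
6 | (R)-2-isopropyl-2-(oxiran-2-ylmethyl)-1,3-dithiane | CC(C)C1(SCCCS1)C[C@@H]1CO1 | intermediate
7 | but-2-yn-1-ol | CC#CCO | starting material
8 | cyclic alkenylalanate (sodium salt; Al bound to O and to C3, cis) | C/C(=C/CO1)[Al-]1(OCCOC)OCCOC.[Na+] | intermediate (not isolated)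
9 | (Z)-3-iodobut-2-en-1-ol | C/C(I)=C/CO | intermediate
10 | 2-{[(Z)-3-iodobut-2-en-1-yl]oxy}tetrahydro-2H-pyran | C/C(I)=C/COC1CCCCO1 | intermediate
11 | (Z)-alkenyllithium from 10 | C/C([Li])=C/COC1CCCCO1 | intermediate (not isolated)
12 | (2S,4Z)-1-(2-isopropyl-1,3-dithian-2-yl)-4-methyl-6-(tetrahydro-2H-pyran-2-yloxy)hex-4-en-2-ol | CC(C)C1(SCCCS1)C[C@@H](O)C/C(C)=C\COC1CCCCO1 | intermediate
13 | TBS ether of 12 | CC(C)C1(SCCCS1)C[C@@H](O[Si](C)(C)C(C)(C)C)C/C(C)=C\COC1CCCCO1 | intermediate
14 | {[(2S,4Z)-6-bromo-1-(2-isopropyl-1,3-dithian-2-yl)-4-methylhex-4-en-2-yl]oxy}(tert-butyl)dimethylsilane | CC(C)C1(SCCCS1)C[C@@H](O[Si](C)(C)C(C)(C)C)C/C(C)=C\CBr | intermediate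
15 | 2-chloropropanoyl chloride | CC(Cl)C(Cl)=O | starting material
16 | N,O-dimethylhydroxylamine hydrochloride | CNOC.Cl | starting material
17 | 2-chloro-N-methoxy-N-methylpropanamide | CC(Cl)C(=O)N(C)OC | intermediate
18 | lithium enolate of 17 | CC(Cl)=C(O[Li])N(C)OC | intermediate (not isolated)
19 | (4Z,7S)-7-[(tert-butyldimethylsilyl)oxy]-2-chloro-8-(2-isopropyl-1,3-dithian-2-yl)-N-methoxy-N,2,5-trimethyloct-4-enamide | CC(C)C1(SCCCS1)C[C@@H](O[Si](C)(C)C(C)(C)C)C/C(C)=C\CC(C)(Cl)C(=O)N(C)OC | intermediate
20 | (5Z,8S)-8-[(tert-butyldimethylsilyl)oxy]-3-chloro-9-(2-isopropyl-1,3-dithian-2-yl)-3,6-dimethylnon-5-en-2-one | CC(C)C1(SCCCS1)C[C@@H](O[Si](C)(C)C(C)(C)C)C/C(C)=C\CC(C)(Cl)C(C)=O | intermediate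
21 | (5Z,8S)-8-[(tert-butyldimethylsilyl)oxy]-3-chloro-3,6,11-trimethyldodec-5-ene-2,10-dione | CC(C)C(=O)C[C@@H](O[Si](C)(C)C(C)(C)C)C/C(C)=C\CC(C)(Cl)C(C)=O | intermediate
22 | (3Z,5S,7Z)-5-[(tert-butyldimethylsilyl)oxy]-10-chloro-2,7,10-trimethyl-3,11-bis[(trimethylsilyl)oxy]dodeca-3,7,11-triene | CC(C)/C(O[Si](C)(C)C)=C/[C@@H](O[Si](C)(C)C(C)(C)C)C/C(C)=C\CC(C)(Cl)C(=C)O[Si](C)(C)C | intermediate
23 | 2-siloxyallyl cation triflate from 22 | CC(C)/C(O[Si](C)(C)C)=C/[C@@H](O[Si](C)(C)C(C)(C)C)C/C(C)=C\C[C+](C)C(=C)O[Si](C)(C)C.[O-]S(=O)(=O)C(F)(F)F | intermediate (not isolated)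
24 | (3R,3aS,4S,8aR)-4-[(tert-butyldimethylsilyl)oxy]-3-isopropyl-6,8a-dimethyl-3-[(trimethylsilyl)oxy]-3,3a,4,5,8,8a-hexahydroazulen-1(2H)-one | O=C1C[C@@](O[Si](C)(C)C)(C(C)C)[C@@H]2[C@@H](O[Si](C)(C)C(C)(C)C)CC(C)=CC[C@@]12C | intermediate (not isolated)
25 | (3R,3aS,4S,8aR)-3,4-dihydroxy-3-isopropyl-6,8a-dimethyl-3,3a,4,5,8,8a-hexahydroazulen-1(2H)-one | O=C1C[C@@](O)(C(C)C)[C@@H]2[C@@H](O)CC(C)=CC[C@@]12C | intermediate
26 | 4-acetoxybenzoyl chloride | CC(=O)Oc1ccc(cc1)C(Cl)=O | starting material
27 | (3R,3aS,4S,8aR)-3-hydroxy-3-isopropyl-6,8a-dimethyl-1-oxo-1,2,3,3a,4,5,8,8a-octahydroazulen-4-yl 4-acetoxybenzoate | O=C1C[C@@](O)(C(C)C)[C@@H]2[C@@H](OC(=O)c3ccc(OC(C)=O)cc3)CC(C)=CC[C@@]12C | intermediate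
28 | (1S,3R,3aS,4S,8aR)-1,3-dihydroxy-3-isopropyl-6,8a-dimethyl-1,2,3,3a,4,5,8,8a-octahydroazulen-4-yl 4-acetoxybenzoate | O[C@H]1C[C@@](O)(C(C)C)[C@@H]2[C@@H](OC(=O)c3ccc(OC(C)=O)cc3)CC(C)=CC[C@@]12C | intermediate
29 | (1S,3R,3aS,4S,8aR)-1-acetoxy-3-hydroxy-3-isopropyl-6,8a-dimethyl-1,2,3,3a,4,5,8,8a-octahydroazulen-4-yl 4-acetoxybenzoate | CC(=O)O[C@H]1C[C@@](O)(C(C)C)[C@@H]2[C@@H](OC(=O)c3ccc(OC(C)=O)cc3)CC(C)=CC[C@@]12C | intermediate
30 | (1S,3R,3aS,4S,8aR)-1-acetoxy-3-hydroxy-3-isopropyl-6,8a-dimethyl-1,2,3,3a,4,5,8,8a-octahydroazulen-4-yl 4-hydroxybenzoate | CC(=O)O[C@H]1C[C@@](O)(C(C)C)[C@@H]2[C@@H](OC(=O)c3ccc(O)cc3)CC(C)=CC[C@@]12C | target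

**Step count and risks**

Total step count: 17. Longest linear sequence: 14 steps (1, 2, 5, 6, 7, 9–17).

Steps most likely to fail:

1. Step 13 (key step). Bonding at the hindered tertiary terminus through a seven-membered transition state may be slow. Proton loss from the cation to 2-siloxydienes, intermolecular capture, or desilylation of the siloxycarbenium ion before the second bond forms could then compete, and the ring fusion may form with poor selectivity. The fallback makes the two bonds in separate known steps, the first by a radical process; it sets out from 19 and comes back at 25. Dithiane removal from 19 (MeI, CaCO3, aqueous MeCN) would give keto amide F1, in which only the isopropyl ketone can enolise. LiN(SiMe3)2/TBSCl would then give the (Z)-tert-butyldimethylsilyl enol ether F2, and MeMgBr the chloro ketone F3. Photoredox alkylation of the enol silane by the α-chloro ketone (fac-Ir(ppy)3, blue light, MeCN; the known radical-polar crossover alkylation of enol silanes by α-halo ketones, here as a 7-exo cyclisation) would give the cycloheptene 1,4-diketone F4. Its C3a centre is α to a ketone and can be equilibrated with base to the all-trans arrangement. LiN(iPr)2 at −78 °C (kinetic methyl ketone enolate, intramolecular aldol addition) would close the five-membered ring to hydroxy ketone F5, and HF·pyridine would return to 25.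

2. Step 12. With two ketones enolised at once, Favorskii-type collapse of the chloro ketone enolate, β-elimination of the silyloxy group, or scrambling of the site and geometry of enolisation at the isopropyl ketone may occur. The fallback forms the two enol silanes at separate stages; it sets out from 19 and comes back at 25. It follows the branch above as far as chloro ketone F3 (through F1 and F2), so that each ketone is enolised while it is the only enolisable carbonyl and the robust TBS enol ether can be purified and its geometry secured. LiN(iPr)2/Me3SiCl on F3 would give the mixed bis(enol silane) F6, the conditions of step 13 would give the bis-TBS cycloadduct F7, and HF·pyridine would give 25.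

3. Step 9. The α-chloro amide enolate may decompose (self-condensation, loss of the N-methoxy group) before it is alkylated. The fallback introduces chlorine after the C–C bond is made; it sets out from 14 and comes back at 19. Alkylation of the lithium enolate of commercially available N-methoxy-N-methylpropanamide with 14 (a standard Weinreb amide enolate alkylation) would give the α-methyl amide F8. Deprotonation of F8 with LiN(iPr)2 and chlorination of the enolate with C2Cl6, which spares the dithiane, would give 19.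

**Further compounds**

F1 | step 13 | (4Z,7S)-7-[(tert-butyldimethylsilyl)oxy]-2-chloro-N-methoxy-N,2,5,10-tetramethyl-9-oxoundec-4-enamide | CC(C)C(=O)C[C@@H](O[Si](C)(C)C(C)(C)C)C/C(C)=C\CC(C)(Cl)C(=O)N(C)OC
F2 | step 13 | (4Z,7S,8Z)-7,9-bis[(tert-butyldimethylsilyl)oxy]-2-chloro-N-methoxy-N,2,5,10-tetramethylundeca-4,8-dienamide | CC(C)/C(O[Si](C)(C)C(C)(C)C)=C/[C@@H](O[Si](C)(C)C(C)(C)C)C/C(C)=C\CC(C)(Cl)C(=O)N(C)OC
F3 | step 13 | (5Z,8S,9Z)-8,10-bis[(tert-butyldimethylsilyl)oxy]-3-chloro-3,6,11-trimethyldodeca-5,9-dien-2-one | CC(C)/C(O[Si](C)(C)C(C)(C)C)=C/[C@@H](O[Si](C)(C)C(C)(C)C)C/C(C)=C\CC(C)(Cl)C(C)=O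
F4 | step 13 | 1-[(1S,2S,7R)-7-acetyl-2-[(tert-butyldimethylsilyl)oxy]-4,7-dimethylcyclohept-4-en-1-yl]-2-methylpropan-1-one | CC(C)C(=O)[C@@H]1[C@@H](O[Si](C)(C)C(C)(C)C)CC(C)=CC[C@@]1(C)C(C)=O
F5 | step 13 | (3R,3aS,4S,8aR)-4-[(tert-butyldimethylsilyl)oxy]-3-hydroxy-3-isopropyl-6,8a-dimethyl-3,3a,4,5,8,8a-hexahydroazulen-1(2H)-one | O=C1C[C@@](O)(C(C)C)[C@@H]2[C@@H](O[Si](C)(C)C(C)(C)C)CC(C)=CC[C@@]12C
F6 | step 12 | (3Z,5S,7Z)-3,5-bis[(tert-butyldimethylsilyl)oxy]-10-chloro-2,7,10-trimethyl-11-[(trimethylsilyl)oxy]dodeca-3,7,11-triene | CC(C)/C(O[Si](C)(C)C(C)(C)C)=C/[C@@H](O[Si](C)(C)C(C)(C)C)C/C(C)=C\CC(C)(Cl)C(=C)O[Si](C)(C)C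
F7 | step 12 | (3R,3aS,4S,8aR)-3,4-bis[(tert-butyldimethylsilyl)oxy]-3-isopropyl-6,8a-dimethyl-3,3a,4,5,8,8a-hexahydroazulen-1(2H)-one | O=C1C[C@@](O[Si](C)(C)C(C)(C)C)(C(C)C)[C@@H]2[C@@H](O[Si](C)(C)C(C)(C)C)CC(C)=CC[C@@]12C
F8 | step 9 | (4Z,7S)-7-[(tert-butyldimethylsilyl)oxy]-8-(2-isopropyl-1,3-dithian-2-yl)-N-methoxy-N,2,5-trimethyloct-4-enamide | CC(C)C1(SCCCS1)C[C@@H](O[Si](C)(C)C(C)(C)C)C/C(C)=C\CC(C)C(=O)N(C)OC
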